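**Assumption:** the SMILES defines no stereocentre and no configuration for the biaryl axis, so none is controlled; compounds 1, 2, 5 and 8 are taken as catalogue chemicals.

## Analysis of the target

The target 14 (C35H26O10) has seven rings in two flavone units. Unit 1 is a 5,7-dihydroxychromen-4-one (benzo ring A, pyranone ring C) whose C2 is bonded to C6 of a 2,2-dimethylchroman (benzene ring B, dihydropyran ring D); unit 2 is an apigenin skeleton (benzo ring E, pyranone ring F, 4-hydroxyphenyl ring G). The units are joined by one biaryl bond, between chroman C8 (ring B, ortho to the ring D oxygen) and C8 of unit 2 (ring E, between the C7 hydroxyl and the ring F oxygen). This bond is the feature the strategy rests on: both of its carbons stand ortho to an oxygen and are the innately nucleophilic C–H positions of their rings, so the bond invites a direct oxidative union of two carbons of like polarity. There is no stereocentre; the biaryl axis carries three ortho substituents, but no configuration is defined for it. The sensitive groups are five phenols (two chelated to the C4 carbonyls), the two C2=C3 bonds of the vinylogous esters (hot alkali, over-reduction) and the tertiary alkyl aryl ether of ring D, which strong Lewis acids open; the phenols are therefore masked as benzyl ethers and freed by hydrogenolysis. The difficulties are the hindered biaryl bond, the choice between C8 and C6 of ring E, and the annulation of the C5 unit of ring D to ring B alone, although rings A and E are far more nucleophilic.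

## Retrosynthetic reasoning

**14 ⇒ 13.** Five O–benzyl bonds are cut and the C3–C4 bond of ring D is taken back to a double bond. A single hydrogenation then finishes the synthesis, and no Lewis acid meets the tertiary ether of ring D. The forward step has to cleave the benzyl ethers and saturate the chromene without reducing the C2=C3 bonds of rings C and F.

**13 ⇒ 12 ⇒ 11 + 1.** Ring C is cut at its O1–C2 bond (oxidative oxa-Michael closure of chalcone 12) and at the C2–C3 bond (aldol condensation of aldehyde 11 with acetophenone 1). Rings A and C are attached only after the biaryl bond exists. A phenol partner that already carried ring A would bring a second phloroglucinol ring into the key step, as nucleophilic as ring E, and cross-coupling would compete with self-coupling. The same building block 1 serves both flavone units.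

**11 ⇒ 9 ⇒ 7 + 8.** Ring D is cut at the C4–C4a bond and at the O–C2 bond. The C5 unit is first tied to the phenol oxygen of 7 with 8 and then moved to carbon by a sigmatropic shift (via 10). This delivers it only to the free ortho carbon of ring B; an electrophilic prenylation would attack C6 of ring E instead.

**7 ⇒ 4 + 5 (key disconnection).** The biaryl bond between the carbon ortho to the hydroxyl of ring B and C8 of ring E is cut into two C–H bonds. Neither partner needs a halogen or a boron group. Compound 5 is the simplest carrier of ring B: it has a free phenol to be oxidised, two equivalent ortho carbons, a formyl group that becomes C2 of ring C, and no nucleophilic ring of its own. Compound 4 brings rings E, F and G complete, so the choice between C8 and C6 is made by the innate reactivity of a finished flavone and no isomerisation of ring F can arise later. The forward reaction must oxidise only 5, bond only through C8 of 4, and stop after one arylation (via keto tautomer 6).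

**4 ⇒ 3 ⇒ 1 + 2.** Ring F is cut in the same way as ring C: oxidative closure of chalcone 3, which comes from condensation of 1 with 2.

## Alternatives that were turned down

**Alternative 1:** (textbook) The same biaryl bond is cut into an aryl iodide and an arylboron partner. The forward key step is a Suzuki–Miyaura coupling of the 8-iodide A1 (from 4 by iodination) with the pinacol boronate A2 of the complete, benzylated unit 1, boron at chroman C8. It was turned down because both partners need their own functionalisation sequence. A2 in particular requires a halogenated chroman aldehyde to be carried through chalcone formation, oxidative cyclisation and Miyaura borylation. The halogen and the boron are placed on exactly the two carbons that are already the most nucleophilic of their rings, so two or three steps are spent on handles that the innate reactivity makes redundant. The route would exceed ten steps, and the coupling would join an aryl iodide flanked by two oxygens with a boronate ortho to oxygen, where protodeboronation competes.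

**Alternative 2:** Biaryl first, heterocycles last. Rings C, F and D are cut together. The forward key step is an acid-induced threefold ring closure of the biaryl tetraketone A3: two cyclodehydrations of 1,3-diketones (from Baker–Venkataraman acyl transfers) and a Markovnikov hydroalkoxylation of the prenyl group. It was turned down because the cascade closes three rings that are each easy, while the hard bond still has to be made earlier, by cross-coupling of two fully ortho-substituted benzene rings. A3 needs two different acyl transfers at two phenols that must be kept apart. In the precursor of ring E the two oxygens ortho to the acyl group must be differentiated, or the 6-aryl isomer of unit 2 forms. The way to A3 costs more than the cascade wins.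

**Alternative 3:** Aryne route. The biaryl bond is cut between a metalated phloroglucinol ether and the chroman-7,8-yne A5, generated with fluoride from the silyl triflate A4; ring E would be acylated and elaborated afterwards. It was turned down on regiochemistry. The ring D oxygen sits beside C8, and an alkoxy group next to an aryne inductively stabilises negative charge on the adjacent aryne carbon. The nucleophile is therefore directed to the remote carbon C7, and the aryl group would end up at the wrong position. No substituent at C6 can override this, since C6 must carry the masked formyl carbon. A4 alone needs about five steps.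

Key step: step 3

## Route

**Step 1**
Reactants: 1 1-[2,4-bis(benzyloxy)-6-hydroxyphenyl]ethan-1-one; 2 4-(benzyloxy)benzaldehyde
Product: 3 (E)-1-[2,4-bis(benzyloxy)-6-hydroxyphenyl]-3-[4-(benzyloxy)phenyl]prop-2-en-1-one
Conditions: KOH (aq. 50 %), EtOH, 25 °C; then aq. HCl
Reagents that add atoms: none
Why: Claisen–Schmidt condensation: the enolate of the acetyl group of 1 adds to the non-enolisable aldehyde 2 and E1cB loss of water gives the thermodynamically favoured (E)-enone; the chelated phenol of 1 stays free for the later ring closure.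

**Step 2**
Reactants: 3 (E)-1-[2,4-bis(benzyloxy)-6-hydroxyphenyl]-3-[4-(benzyloxy)phenyl]prop-2-en-1-one
Product: 4 5,7-bis(benzyloxy)-2-[4-(benzyloxy)phenyl]-4H-chromen-4-one
Conditions: I2 (10 mol %), DMSO, 130 °C
Reagents that add atoms: none
Why: Iodine-catalysed oxidative cyclisation of a 2'-hydroxychalcone (6-endo oxa-Michael closure of ring F, α-iodination, loss of HI); DMSO reoxidises HI to iodine, and benzyl aryl ethers are stable under these conditions.

**Step 3**
Reactants: 4 5,7-bis(benzyloxy)-2-[4-(benzyloxy)phenyl]-4H-chromen-4-one; 5 4-hydroxybenzaldehyde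
Product: 7 3-{5,7-bis(benzyloxy)-2-[4-(benzyloxy)phenyl]-4-oxo-4H-chromen-8-yl}-4-hydroxybenzaldehyde, via keto tautomer 6 (not isolated)
Conditions: FeCl3 (10 mol %), t-BuOOt-Bu (1.5 equiv), 5 (3 equiv), HFIP/CH2Cl2, 25 °C
Reagents that add atoms: none
Why: Proposed new method: trivalent iron binds the only phenol in the flask (5) as an iron phenolate, and the peroxide oxidises this complex to an iron-bound phenoxyl radical of 5, which is electrophilic at the two carbons ortho to oxygen because the para carbon carries the formyl group; C8 of 4, the most nucleophilic arene carbon present, adds to it, and loss of an electron and a proton from the radical adduct gives the keto tautomer 6, which enolises to 7. The closest known reaction type is the iron-catalysed oxidative cross-coupling of phenols with electron-rich arenes in HFIP; new here are a phenol with a para-formyl group and a flavone as the arene. The step closes no ring and sets no stereocentre; the new biaryl axis has no defined configuration in the target. Cross-coupling should win over homo-coupling because the two roles are separated by structure: 5 is the only O–H donor and, with its para-formyl group, a poor carbon nucleophile, whereas 4 has no O–H group to bind iron and is the only electron-rich arene. The two ortho carbons of 5 are equivalent, so the phenol side has no regiochemical choice. On 4, C8 is para to the C5 oxygen, ortho to the C7 oxygen and flanked on one side only by the unsubstituted ring oxygen, whereas C6 lies between two benzyloxy groups and C3 is only the α-carbon of a vinylogous ester; electrophilic substitution of 5,7-dialkoxyflavones by iodine/silver salts is known to go to C8. The excess of cheap 5 keeps the product phenol 7 from being oxidised and arylated a second time. HFIP stabilises the radical and cationic intermediates and, by hydrogen bonding to the phenoxyl oxygen, favours C–C over C–O bond formation.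

**Step 4**
Reactants: 7 3-{5,7-bis(benzyloxy)-2-[4-(benzyloxy)phenyl]-4-oxo-4H-chromen-8-yl}-4-hydroxybenzaldehyde; 8 3-chloro-3-methylbut-1-yne
Product: 9 3-{5,7-bis(benzyloxy)-2-[4-(benzyloxy)phenyl]-4-oxo-4H-chromen-8-yl}-4-[(2-methylbut-3-yn-2-yl)oxy]benzaldehyde
Conditions: DBU, CuCl2·2H2O (1 mol %), MeCN, 0 °C
Reagents that add atoms: none
Why: Copper-catalysed O-alkylation of a phenol with a tertiary propargylic chloride, a method suited to hindered and electron-poor phenols at 0 °C; aldehyde, flavone and benzyl ethers are inert to DBU at this temperature.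

**Step 5**
Reactants: 9 3-{5,7-bis(benzyloxy)-2-[4-(benzyloxy)phenyl]-4-oxo-4H-chromen-8-yl}-4-[(2-methylbut-3-yn-2-yl)oxy]benzaldehyde
Product: 11 8-{5,7-bis(benzyloxy)-2-[4-(benzyloxy)phenyl]-4-oxo-4H-chromen-8-yl}-2,2-dimethyl-2H-chromene-6-carbaldehyde, via allenylphenol 10 (not isolated)
Conditions: PhNEt2, 190 °C
Reagents that add atoms: none
Why: Aromatic propargyl Claisen rearrangement: the [3,3] shift can only go to the one free ortho carbon of ring B, enolisation gives 10, and a 1,5-hydrogen shift followed by an oxa-6π electrocyclisation closes ring D as the 2,2-dimethyl-2H-chromene. This is the standard route from para-acyl phenols to 2,2-dimethylchromenes, and nothing else in 9 reacts thermally at 190 °C.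

**Step 6**
Reactants: 11 8-{5,7-bis(benzyloxy)-2-[4-(benzyloxy)phenyl]-4-oxo-4H-chromen-8-yl}-2,2-dimethyl-2H-chromene-6-carbaldehyde; 1 1-[2,4-bis(benzyloxy)-6-hydroxyphenyl]ethan-1-one
Product: 12 (E)-1-[2,4-bis(benzyloxy)-6-hydroxyphenyl]-3-(8-{5,7-bis(benzyloxy)-2-[4-(benzyloxy)phenyl]-4-oxo-4H-chromen-8-yl}-2,2-dimethyl-2H-chromen-6-yl)prop-2-en-1-one
Conditions: KOH (aq. 50 %), EtOH/THF, 25 °C; then aq. HCl
Reagents that add atoms: none
Why: Second Claisen–Schmidt condensation, with 11 as the non-enolisable aldehyde; the oxygen of ring B is now an ether, so no phenolate deactivates the aldehyde, and 25 °C spares ring F.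

**Step 7**
Reactants: 12 (E)-1-[2,4-bis(benzyloxy)-6-hydroxyphenyl]-3-(8-{5,7-bis(benzyloxy)-2-[4-(benzyloxy)phenyl]-4-oxo-4H-chromen-8-yl}-2,2-dimethyl-2H-chromen-6-yl)prop-2-en-1-one
Product: 13 5,7-bis(benzyloxy)-8-{6-[5,7-bis(benzyloxy)-4-oxo-4H-chromen-2-yl]-2,2-dimethyl-2H-chromen-8-yl}-2-[4-(benzyloxy)phenyl]-4H-chromen-4-one
Conditions: I2 (10 mol %), DMSO, 120 °C
Reagents that add atoms: none
Why: The iodine/DMSO oxidative cyclisation of step 2 closes ring C through the free chelated hydroxyl of 12; catalytic iodine and the lower temperature are chosen to spare the chromene double bond.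

**Step 8**
Reactants: 13 5,7-bis(benzyloxy)-8-{6-[5,7-bis(benzyloxy)-4-oxo-4H-chromen-2-yl]-2,2-dimethyl-2H-chromen-8-yl}-2-[4-(benzyloxy)phenyl]-4H-chromen-4-one
Product: 14 8-[6-(5,7-dihydroxy-4-oxo-4H-chromen-2-yl)-2,2-dimethyl-3,4-dihydro-2H-chromen-8-yl]-5,7-dihydroxy-2-(4-hydroxyphenyl)-4H-chromen-4-one
Conditions: H2 (1 atm), Pd/C (10 wt %), THF/MeOH, 25 °C
Reagents that add atoms: none
Why: Heterogeneous hydrogenation: hydrogenolysis of the five benzyl aryl ethers and saturation of the cis-disubstituted, styrene-type C3=C4 bond of ring D should proceed under the same mild conditions, whereas the C2=C3 bonds of rings C and F (trisubstituted vinylogous esters) are reduced much more slowly. No acid meets the tertiary ether and no stereocentre is formed.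

## Compound list

1 | 1-[2,4-bis(benzyloxy)-6-hydroxyphenyl]ethan-1-one | CC(=O)c1c(O)cc(OCc2ccccc2)cc1OCc1ccccc1 | starting material
2 | 4-(benzyloxy)benzaldehyde | O=Cc1ccc(OCc2ccccc2)cc1 | starting material
3 | (E)-1-[2,4-bis(benzyloxy)-6-hydroxyphenyl]-3-[4-(benzyloxy)phenyl]prop-2-en-1-one | O=C(/C=C/c1ccc(OCc2ccccc2)cc1)c1c(O)cc(OCc2ccccc2)cc1OCc1ccccc1 | intermediate
4 | 5,7-bis(benzyloxy)-2-[4-(benzyloxy)phenyl]-4H-chromen-4-one | O=c1cc(-c2ccc(OCc3ccccc3)cc2)oc2cc(OCc3ccccc3)cc(OCc3ccccc3)c12 | intermediate
5 | 4-hydroxybenzaldehyde | O=Cc1ccc(O)cc1 | starting material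
6 | 3-{5,7-bis(benzyloxy)-2-[4-(benzyloxy)phenyl]-4-oxo-4H-chromen-8-yl}-4-oxocyclohexa-1,5-diene-1-carbaldehyde (racemic keto tautomer of 7, not isolated) | O=CC1=CC(c2c(OCc3ccccc3)cc(OCc3ccccc3)c3c(=O)cc(-c4ccc(OCc5ccccc5)cc4)oc23)C(=O)C=C1 | intermediate
7 | 3-{5,7-bis(benzyloxy)-2-[4-(benzyloxy)phenyl]-4-oxo-4H-chromen-8-yl}-4-hydroxybenzaldehyde | O=Cc1ccc(O)c(-c2c(OCc3ccccc3)cc(OCc3ccccc3)c3c(=O)cc(-c4ccc(OCc5ccccc5)cc4)oc23)c1 | intermediate
8 | 3-chloro-3-methylbut-1-yne | C#CC(C)(C)Cl | starting material
9 | 3-{5,7-bis(benzyloxy)-2-[4-(benzyloxy)phenyl]-4-oxo-4H-chromen-8-yl}-4-[(2-methylbut-3-yn-2-yl)oxy]benzaldehyde | O=Cc1ccc(OC(C)(C)C#C)c(-c2c(OCc3ccccc3)cc(OCc3ccccc3)c3c(=O)cc(-c4ccc(OCc5ccccc5)cc4)oc23)c1 | intermediate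
10 | 3-{5,7-bis(benzyloxy)-2-[4-(benzyloxy)phenyl]-4-oxo-4H-chromen-8-yl}-4-hydroxy-5-(3-methylbuta-1,2-dien-1-yl)benzaldehyde (not isolated) | CC(C)=C=Cc1cc(C=O)cc(-c2c(OCc3ccccc3)cc(OCc3ccccc3)c3c(=O)cc(-c4ccc(OCc5ccccc5)cc4)oc23)c1O | intermediate
11 | 8-{5,7-bis(benzyloxy)-2-[4-(benzyloxy)phenyl]-4-oxo-4H-chromen-8-yl}-2,2-dimethyl-2H-chromene-6-carbaldehyde | CC1(C)C=Cc2cc(C=O)cc(-c3c(OCc4ccccc4)cc(OCc4ccccc4)c4c(=O)cc(-c5ccc(OCc6ccccc6)cc5)oc34)c2O1 | intermediate
12 | (E)-1-[2,4-bis(benzyloxy)-6-hydroxyphenyl]-3-(8-{5,7-bis(benzyloxy)-2-[4-(benzyloxy)phenyl]-4-oxo-4H-chromen-8-yl}-2,2-dimethyl-2H-chromen-6-yl)prop-2-en-1-one | CC1(C)C=Cc2cc(/C=C/C(=O)c3c(O)cc(OCc4ccccc4)cc3OCc3ccccc3)cc(-c3c(OCc4ccccc4)cc(OCc4ccccc4)c4c(=O)cc(-c5ccc(OCc6ccccc6)cc5)oc34)c2O1 | intermediate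
13 | 5,7-bis(benzyloxy)-8-{6-[5,7-bis(benzyloxy)-4-oxo-4H-chromen-2-yl]-2,2-dimethyl-2H-chromen-8-yl}-2-[4-(benzyloxy)phenyl]-4H-chromen-4-one | CC1(C)C=Cc2cc(-c3cc(=O)c4c(OCc5ccccc5)cc(OCc5ccccc5)cc4o3)cc(-c3c(OCc4ccccc4)cc(OCc4ccccc4)c4c(=O)cc(-c5ccc(OCc6ccccc6)cc5)oc34)c2O1 | intermediate
14 | 8-[6-(5,7-dihydroxy-4-oxo-4H-chromen-2-yl)-2,2-dimethyl-3,4-dihydro-2H-chromen-8-yl]-5,7-dihydroxy-2-(4-hydroxyphenyl)-4H-chromen-4-one | CC1(C)CCc2cc(-c3cc(=O)c4c(O)cc(O)cc4o3)cc(-c3c(O)cc(O)c4c(=O)cc(-c5ccc(O)cc5)oc34)c2O1 | target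

## Step count and least certain steps

Total step count: 8. Longest linear sequence: 8 steps (1 → 3 → 4 → 7 → 9 → 11 → 12 → 13 → 14).

**Step 3 (key step, proposed new method).** Several processes can divert it:
- oxidation of the arene 4 in place of the phenol 5, followed by self-coupling of 4;
- attack through C6 or C3 of 4 in place of C8;
- C–O in place of C–C bond formation;
- hydrogen abstraction by tert-butoxyl radicals at benzylic positions or at the formyl group;
- a second arylation of the product phenol;
- loss of the chelated benzyl group at the C5 oxygen under the Lewis acid.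

The cause is that 5 is harder to oxidise than the phenols for which this reaction type is established, and 4 is a weaker nucleophile than trialkoxybenzenes. The fallback uses known cross-coupling chemistry, sets out from 4 and 5 and returns at 7. Iodination of 4 (I2, CF3CO2Ag, CH2Cl2) gives 5,7-bis(benzyloxy)-2-[4-(benzyloxy)phenyl]-8-iodo-4H-chromen-4-one F1. Iodination of 5 (I2, KI, aq. NH3) gives 4-hydroxy-3-iodobenzaldehyde F2. Miyaura borylation of F2 (B2pin2, PdCl2(dppf), KOAc, dioxane, 80 °C) gives 4-hydroxy-3-(4,4,5,5-tetramethyl-1,3,2-dioxaborolan-2-yl)benzaldehyde F3. Suzuki–Miyaura coupling of F1 with F3 (Pd(OAc)2, SPhos, K3PO4, toluene/water, 90 °C) gives 7.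

**Step 7.** Iodine or the HI formed may add to the electron-rich C3=C4 bond of the chromene, or the acid may oligomerise it, before ring C is closed. The fallback saturates ring D first; it sets out from 11 and returns at 14. Homogeneous hydrogenation of 11 (RhCl(PPh3)3, H2, benzene/EtOH, 25 °C; aldehyde and benzyl ethers untouched) gives 8-{5,7-bis(benzyloxy)-2-[4-(benzyloxy)phenyl]-4-oxo-4H-chromen-8-yl}-2,2-dimethylchroman-6-carbaldehyde F4. Claisen–Schmidt condensation of F4 with 1 gives (E)-1-[2,4-bis(benzyloxy)-6-hydroxyphenyl]-3-(8-{5,7-bis(benzyloxy)-2-[4-(benzyloxy)phenyl]-4-oxo-4H-chromen-8-yl}-2,2-dimethylchroman-6-yl)prop-2-en-1-one F5. Iodine/DMSO cyclisation of F5 gives 5,7-bis(benzyloxy)-8-{6-[5,7-bis(benzyloxy)-4-oxo-4H-chromen-2-yl]-2,2-dimethylchroman-8-yl}-2-[4-(benzyloxy)phenyl]-4H-chromen-4-one F6. Hydrogenolysis of F6 (H2, Pd/C) gives 14.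

**Step 5.** The [3,3] shift may be slow, because ring B is electron-poor and the ortho aryl group crowds the ether, so that thermal cleavage of the tertiary propargyl ether back to the phenol competes at 190 °C. The fallback builds ring D through a prenylphenol; it sets out from 9 and returns at 14. Semi-hydrogenation of 9 (H2, Pd/CaCO3 poisoned with Pb(OAc)2, quinoline) gives 3-{5,7-bis(benzyloxy)-2-[4-(benzyloxy)phenyl]-4-oxo-4H-chromen-8-yl}-4-[(2-methylbut-3-en-2-yl)oxy]benzaldehyde F7. Its allyl Claisen rearrangement needs far less heat (toluene, 110 °C) and gives 3-{5,7-bis(benzyloxy)-2-[4-(benzyloxy)phenyl]-4-oxo-4H-chromen-8-yl}-4-hydroxy-5-(3-methylbut-2-en-1-yl)benzaldehyde F8. Acid (p-TsOH, toluene, 60 °C) closes ring D by Markovnikov hydroalkoxylation to the chroman aldehyde F4, which goes on through the chalcone F5 and the biflavone F6 to 14 as described for step 7.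

**Step 6.** Hydroxide may open ring F (retro-oxa-Michael cleavage of the vinylogous ester) during the long condensation of a hindered, para-alkoxy-deactivated aldehyde. The fallback avoids hydroxide; it sets out from 11 and 1 and returns at 13. Pyrrolidine-mediated condensation (pyrrolidine, EtOH, 78 °C; enamine/iminium pathway with oxa-Michael closure in the same pot) gives racemic 5,7-bis(benzyloxy)-2-(8-{5,7-bis(benzyloxy)-2-[4-(benzyloxy)phenyl]-4-oxo-4H-chromen-8-yl}-2,2-dimethyl-2H-chromen-6-yl)chroman-4-one F9. Dehydrogenation of F9 (I2, DMSO, 120 °C) gives 13.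

## Further compounds

F1 | step 3 | 5,7-bis(benzyloxy)-2-[4-(benzyloxy)phenyl]-8-iodo-4H-chromen-4-one | O=c1cc(-c2ccc(OCc3ccccc3)cc2)oc2c(I)c(OCc3ccccc3)cc(OCc3ccccc3)c12
F2 | step 3 | 4-hydroxy-3-iodobenzaldehyde | O=Cc1ccc(O)c(I)c1
F3 | step 3 | 4-hydroxy-3-(4,4,5,5-tetramethyl-1,3,2-dioxaborolan-2-yl)benzaldehyde | O=Cc1ccc(O)c(B2OC(C)(C)C(C)(C)O2)c1
F4 | step 7 | 8-{5,7-bis(benzyloxy)-2-[4-(benzyloxy)phenyl]-4-oxo-4H-chromen-8-yl}-2,2-dimethylchroman-6-carbaldehyde | CC1(C)CCc2cc(C=O)cc(-c3c(OCc4ccccc4)cc(OCc4ccccc4)c4c(=O)cc(-c5ccc(OCc6ccccc6)cc5)oc34)c2O1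
F5 | step 7 | (E)-1-[2,4-bis(benzyloxy)-6-hydroxyphenyl]-3-(8-{5,7-bis(benzyloxy)-2-[4-(benzyloxy)phenyl]-4-oxo-4H-chromen-8-yl}-2,2-dimethylchroman-6-yl)prop-2-en-1-one | CC1(C)CCc2cc(/C=C/C(=O)c3c(O)cc(OCc4ccccc4)cc3OCc3ccccc3)cc(-c3c(OCc4ccccc4)cc(OCc4ccccc4)c4c(=O)cc(-c5ccc(OCc6ccccc6)cc5)oc34)c2O1
F6 | step 7 | 5,7-bis(benzyloxy)-8-{6-[5,7-bis(benzyloxy)-4-oxo-4H-chromen-2-yl]-2,2-dimethylchroman-8-yl}-2-[4-(benzyloxy)phenyl]-4H-chromen-4-one | CC1(C)CCc2cc(-c3cc(=O)c4c(OCc5ccccc5)cc(OCc5ccccc5)cc4o3)cc(-c3c(OCc4ccccc4)cc(OCc4ccccc4)c4c(=O)cc(-c5ccc(OCc6ccccc6)cc5)oc34)c2O1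
F7 | step 5 | 3-{5,7-bis(benzyloxy)-2-[4-(benzyloxy)phenyl]-4-oxo-4H-chromen-8-yl}-4-[(2-methylbut-3-en-2-yl)oxy]benzaldehyde | O=Cc1ccc(OC(C)(C)C=C)c(-c2c(OCc3ccccc3)cc(OCc3ccccc3)c3c(=O)cc(-c4ccc(OCc5ccccc5)cc4)oc23)c1
F8 | step 5 | 3-{5,7-bis(benzyloxy)-2-[4-(benzyloxy)phenyl]-4-oxo-4H-chromen-8-yl}-4-hydroxy-5-(3-methylbut-2-en-1-yl)benzaldehyde | CC(C)=CCc1cc(C=O)cc(-c2c(OCc3ccccc3)cc(OCc3ccccc3)c3c(=O)cc(-c4ccc(OCc5ccccc5)cc4)oc23)c1O
F9 | step 6 | 5,7-bis(benzyloxy)-2-(8-{5,7-bis(benzyloxy)-2-[4-(benzyloxy)phenyl]-4-oxo-4H-chromen-8-yl}-2,2-dimethyl-2H-chromen-6-yl)chroman-4-one (racemic) | CC1(C)C=Cc2cc(C3CC(=O)c4c(OCc5ccccc5)cc(OCc5ccccc5)cc4O3)cc(-c3c(OCc4ccccc4)cc(OCc4ccccc4)c4c(=O)cc(-c5ccc(OCc6ccccc6)cc5)oc34)c2O1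
A1 | alternative 1 | 5,7-bis(benzyloxy)-2-[4-(benzyloxy)phenyl]-8-iodo-4H-chromen-4-one | O=c1cc(-c2ccc(OCc3ccccc3)cc2)oc2c(I)c(OCc3ccccc3)cc(OCc3ccccc3)c12
A2 | alternative 1 | 5,7-bis(benzyloxy)-2-[2,2-dimethyl-8-(4,4,5,5-tetramethyl-1,3,2-dioxaborolan-2-yl)chroman-6-yl]-4H-chromen-4-one | CC1(C)CCc2cc(-c3cc(=O)c4c(OCc5ccccc5)cc(OCc5ccccc5)cc4o3)cc(B3OC(C)(C)C(C)(C)O3)c2O1
A3 | alternative 2 | 1-[2,4-bis(benzyloxy)-6-hydroxyphenyl]-3-[3-(4,6-bis(benzyloxy)-3-{3-[4-(benzyloxy)phenyl]-3-oxopropanoyl}-2-hydroxyphenyl)-4-hydroxy-5-(3-methylbut-2-en-1-yl)phenyl]propane-1,3-dione | CC(C)=CCc1cc(C(=O)CC(=O)c2c(O)cc(OCc3ccccc3)cc2OCc2ccccc2)cc(-c2c(O)c(C(=O)CC(=O)c3ccc(OCc4ccccc4)cc3)c(OCc3ccccc3)cc2OCc2ccccc2)c1O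
A4 | alternative 3 | 6-(1,3-dioxolan-2-yl)-2,2-dimethyl-8-(trimethylsilyl)chroman-7-yl trifluoromethanesulfonate | CC1(C)CCc2cc(C3OCCO3)c(OS(=O)(=O)C(F)(F)F)c([Si](C)(C)C)c2O1
A5 | alternative 3 | 6-(1,3-dioxolan-2-yl)-2,2-dimethyl-7,8-didehydrochroman (aryne) | CC1(C)CCC2=C(O1)C#CC(C3OCCO3)=C2
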